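**Time first.** Time is what I must judge for Sunday's flask: is 57 min a resting point for J, or past a top? I leave its charge as written, L 0.500 M and Z 3.10 M, and keep that one reading, to be held against the highest J I reckon.

common to all: L 0.500 M

| flask | Z | J | time |
|---|---|---|---|
| Thursday's | 1.25 M |  |  |
| Tuesday's | 1.90 M |  |  |
| Wednesday's | 1.25 M | 0.250 M |  |
| Sunday's | 3.10 M |  | 57 min |

| run | time / min | [J] / M |
|---|---|---|
| Thursday's run | 2.0 | 0.0192 |
| Thursday's run | 6.2 | 0.0552 |
| Thursday's run | 12 | 0.1021 |
| Thursday's run | 19 | 0.1367 |
| Thursday's run | 27 | 0.1740 |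
| Thursday's run | 36 | 0.2004 |
| Thursday's run | 46 | 0.2175 |
| Thursday's run | 57 | 0.2292 |
| Tuesday's run | 2.0 | 0.0221 |
| Tuesday's run | 6.2 | 0.0685 |
| Tuesday's run | 12 | 0.1176 |
| Tuesday's run | 19 | 0.1676 |
| Tuesday's run | 27 | 0.1957 |
| Tuesday's run | 36 | 0.2225 |
| Tuesday's run | 46 | 0.2330 |
| Tuesday's run | 57 | 0.2351 |
| Wednesday's run | 2.0 | 0.2650 |
| Wednesday's run | 6.2 | 0.2917 |
| Wednesday's run | 12 | 0.3148 |
| Wednesday's run | 19 | 0.3403 |
| Wednesday's run | 27 | 0.3566 |
| Wednesday's run | 36 | 0.3666 |
| Wednesday's run | 46 | 0.3689 |
| Wednesday's run | 57 | 0.3693 |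

(each reading ± 0.002 M)

* reaction order in [Z] at the outset, round the charge of the Thursday's run, defined at two percent of the L turned into J
* J in the Sunday's run at 57 min, as a share of the L charged

- Overall: L + Z -> J.
- Constant volume, constant temperature.
- Bound and free are read together.
- An order is taken over about fifteen percent of the charge, up and down.

**One J molecule.** Wednesday's and Thursday's flasks had the same L and Z. If L falls alike in both, Wednesday's surplus of J is the added J still surviving. At 36 min the added 0.250 M has shrunk to 0.166 M, so each J is lost at a pseudo-first-order rate λ of 0.0113 min⁻¹.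

**One L molecule.** Counting Thursday's J at 6.2 min as turned L, each L goes at κ = 0.0189 min⁻¹. The fork ratio q, the chance per molecule that J is taken over the chance that L is taken, is then λ/κ = 0.601, a selectivity factor. I assume both steps use Z alike, so that q holds at any Z.

**The top.** J gains κL and loses qκJ, so it tops where qJ = L. With x the share of L remaining, J as a share of L charged is (x^q − x)/(1 − q). The top lies at x = 27.9% and gives 46.4%. Tuesday's last reading, which played no part in this, stands at 47.0%.

**Sunday's clock.** Tuesday's and Thursday's readings at 6.2 min give an order in Z of 0.516, a reading with its scatter. That makes Sunday's κ 0.0301 min⁻¹, held at its early value. At 57 min this leaves x = 17.9%, lower than at the top, so I expect J past its top, at 44.3%.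

**Forecast and result.** The forecast gives an order of 0.5 and 47.3% (45% to 49.5%), judging that “the stopping point looks set by L and J, not by Z”; its share is higher than mine. The flask gives 0.58 and 44.1%.

    L + Z → J + E (0.06480 M⁻¹ min⁻¹)
    2 Z ⇌ Z2, settled at all times (4.690 M⁻¹)
    J + Z → X (0.03792 M⁻¹ min⁻¹)

**Past the top.** Sunday's 44.1% lies 2.3 percentage points under my top. In Sunday's flask, with my x, the ratio qJ/L, loss of J over gain, stands at 1.48, so by this reckoning J is falling at 57 min. The step J + Z → X is the reason: Sunday's run without it gives 84.1%. That step accounts for 72% of what is missing from Sunday's J.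

All runs stem from a simulated flask for an exercise, noise included.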